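**Retrosynthetic overview**

- Feature: furans A and B are both 2,4-disubstituted, so in each ring the carbons C2–C3=C4(–C5) are the backbone of a 2-alkyl-1,3-diene whose two ends, C2 and C5, are bridged by the ring oxygen. Furan C is a plain 3-furyl cap, and the single (S)-centre lies in the saturated tether between A and B.
- Key disconnection: all four C–O bonds of furans A and B are cut back to an acyclic (S)-bis-diene with silyl ether and alkyl chloride ends. In the forward direction this is a twofold singlet-oxygen [4+2] addition, base-induced peroxide opening and dehydration in one flask. Rings A and B form together; ring C is attached ready-made afterwards.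
- After the key step: chloride → iodide → alkylzinc and Negishi coupling with 3-bromofuran, then desilylation, MnO2 oxidation, Wittig reaction and saponification to the (E)-2-methylacrylic acid.
- Bis-diene: diene B by Suzuki coupling (alkenylboronate + 2-bromo-5-chloropent-1-ene), diene A by Negishi coupling (alkylzinc + 2-triflyloxy-1,3-diene), both on one iodo-alkenylboronate. That compound comes from (S)-citronellal by Ohira–Bestmann alkynylation, ozonolysis/reduction, iodination and hydroboration; C3 of citronellal becomes the (S)-centre and no bond to it is made or broken.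

Key step: step 10

Remark: the three-carbon arm that later carries furan C is taken through the oxygenation as a primary chloride, which is inert to zinc, palladium, singlet oxygen and Et3N and needs no deprotection before it is activated as the iodide.

**Route**

Step 1
Reactants: 1 (S)-citronellal
Product: 2 (S)-4,8-dimethylnon-7-en-1-yne
Conditions: dimethyl (1-diazo-2-oxopropyl)phosphonate, K2CO3, MeOH, 0 °C → rt
Reagents that add atoms: dimethyl (1-diazo-2-oxopropyl)phosphonate, COP(=O)(OC)C(=[N+]=[N-])C(C)=O
Why: Ohira–Bestmann variant of the Seyferth–Gilbert homologation: methanolysis frees the diazomethylphosphonate anion, which adds to the aldehyde, and after loss of phosphate and N2 the alkylidene carbene rearranges by 1,2-hydride shift to the terminal alkyne; the stereocentre is β to the carbonyl, not enolisable, and is carried over unchanged.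

Step 2
Reactants: 2 (S)-4,8-dimethylnon-7-en-1-yne
Product: 3 (S)-4-methylhept-6-yn-1-ol
Conditions: O3, CH2Cl2/MeOH, −78 °C (Sudan Red 7B end point); then NaBH4, −78 °C → rt
Reagents that add atoms: ozone, [O-][O+]=O
Why: Ozonolysis with reductive work-up: ozone attacks the electron-rich trisubstituted alkene far faster than the terminal alkyne (the dye end point guards against over-ozonation), and NaBH4 reduces the peroxidic products directly to the primary alcohol.

Step 3
Reactants: 3 (S)-4-methylhept-6-yn-1-ol
Product: 4 (S)-7-iodo-4-methylhept-1-yne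
Conditions: I2, PPh3, imidazole, CH2Cl2, 0 °C → rt
Reagents that add atoms: iodine, II
Why: Appel-type iodination: the alkoxyphosphonium ion of the primary alcohol is displaced by iodide in an SN2 step that leaves the alkyne and the remote stereocentre alone.

Step 4
Reactants: 4 (S)-7-iodo-4-methylhept-1-yne
Product: 5 2-[(1E,4S)-7-iodo-4-methylhept-1-en-1-yl]-4,4,5,5-tetramethyl-1,3,2-dioxaborolane
Conditions: pinacolborane, Cy2BH (5 mol%), neat, rt
Reagents that add atoms: pinacolborane, CC1(C)OBOC1(C)C
Why: Hydroboration of a terminal alkyne: Cy2BH adds syn and anti-Markovnikov and passes the alkenyl group on to pinacolborane, which should give only the (E)-alkenylboronate, while the primary C–I bond is inert to neutral boranes.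

Step 5
Reactants: 6 (tert-butyldimethylsilyloxy)acetaldehyde; 7 1-(triphenylphosphoranylidene)propan-2-one
Product: 8 (E)-5-[(tert-butyldimethylsilyl)oxy]pent-3-en-2-one
Conditions: CH2Cl2, rt
Reagents that add atoms: none
Why: Wittig reaction of a stabilised acyl ylide with an unhindered aldehyde, which should give the (E)-enone as is usual for stabilised ylides.

Step 6
Reactants: 8 (E)-5-[(tert-butyldimethylsilyl)oxy]pent-3-en-2-one
Product: 9 (3E)-5-[(tert-butyldimethylsilyl)oxy]penta-1,3-dien-2-yl trifluoromethanesulfonate
Conditions: KN(SiMe3)2, THF, −78 °C; then PhNTf2, −78 → 0 °C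
Reagents that add atoms: N-phenylbis(trifluoromethanesulfonimide), O=S(=O)(N(c1ccccc1)S(=O)(=O)C(F)(F)F)C(F)(F)F
Why: Enol triflate formation under kinetic control: the hindered amide base removes a methyl (α′) proton at −78 °C to give the cross-conjugated dienolate, which is O-sulfonylated by PhNTf2 with the (E)-alkene untouched.

Step 7
Reactants: 5 2-[(1E,4S)-7-iodo-4-methylhept-1-en-1-yl]-4,4,5,5-tetramethyl-1,3,2-dioxaborolane; 9 (3E)-5-[(tert-butyldimethylsilyl)oxy]penta-1,3-dien-2-yl trifluoromethanesulfonate
Product: 11 tert-butyldimethyl{[(2E,8S,10E)-8-methyl-4-methylidene-11-(4,4,5,5-tetramethyl-1,3,2-dioxaborolan-2-yl)undeca-2,10-dien-1-yl]oxy}silane (diene A alkenylboronate), via alkylzinc iodide 10 (not isolated)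
Conditions: Zn dust (activated by BrCH2CH2Br, TMSCl), THF, 40 °C; then 9, PdCl2(dppf) (5 mol%), THF, rt → 45 °C
Reagents that add atoms: none
Why: Negishi coupling: zinc inserts into the primary C–I bond and the alkylzinc iodide couples with the alkenyl triflate at palladium (dppf favours reductive elimination over β-hydride elimination); no base is present, so the pinacol boronate does not transmetalate and is kept for step 9.

Step 8
Reactants: 12 5-chloropent-1-yne
Product: 14 2-bromo-5-chloropent-1-ene, via (Z)-2-bromoalkenyl-9-BBN 13 (not isolated)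
Conditions: B-bromo-9-BBN, CH2Cl2, 0 °C; then AcOH, 0 °C → rt
Reagents that add atoms: B-bromo-9-borabicyclo[3.3.1]nonane, BrB1C2CCCC1CCC2
Why: Haloboration: B-bromo-9-BBN adds B–Br cis and Markovnikov across the terminal alkyne and acetic acid protonolyses the alkenyl C–B bond, which should leave the 2-bromo-1-alkene; the alkyl chloride does not react.

Step 9
Reactants: 11 diene A alkenylboronate; 14 2-bromo-5-chloropent-1-ene
Product: 15 tert-butyl{[(2E,8S,10E)-15-chloro-8-methyl-4,12-dimethylidenepentadeca-2,10-dien-1-yl]oxy}dimethylsilane (bis-diene)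
Conditions: Pd(PPh3)4 (5 mol%), K3PO4 (aq.), THF, 50 °C
Reagents that add atoms: none
Why: Suzuki–Miyaura coupling of an (E)-alkenylboronate with a 1,1-disubstituted alkenyl bromide proceeds with retention at both partners and should give the second (E)-2-alkyl-1,3-diene; the primary chloride, the silyl ether and diene A are inert to Pd(PPh3)4 and aqueous phosphate.

Step 10
Reactants: 15 bis-diene
Product: 18 tert-butyl({4-[(4S)-5-[4-(3-chloropropyl)furan-2-yl]-4-methylpentyl]furan-2-yl}methoxy)dimethylsilane (furan A–furan B chloride), via bis-dioxine 16 (not isolated), via bis(hydroxy enal) 17 (not isolated)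
Conditions: O2, tetraphenylporphyrin (2 mol%), CH2Cl2, visible light, 0 °C; Ar purge, then Et3N (20 mol%), 0 °C → rt; then PPTS (40 mol%), 4 Å MS, rt
Reagents that add atoms: oxygen, O=O
Why: Each (E)-2-alkyl-1,3-diene reacts in its s-cis conformer with tetraphenylporphyrin-sensitised singlet oxygen in a concerted suprafacial [4+2] cycloaddition that joins one oxygen to each diene terminus and gives a 3,6-dihydro-1,2-dioxine; Et3N then removes a proton next to the peroxide (Kornblum–DeLaMare rearrangement), the O–O bond breaks, and a cis-4-hydroxy-enal results. The closest known reaction type is the photooxygenation of acyclic 1,3-dienes to dihydrodioxines and their base- and acid-mediated conversion into furans, used here twice in one molecule. Furan A and furan B each close by 5-exo-trig addition of the hydroxyl group to the cis-formyl group (hemiacetal), and PPTS then removes water to aromatise, so that the ring oxygen spans the former CH and CH2 termini of the diene. The two peroxide-bearing CH centres of 16 form without control and vanish on aromatisation, and the (S)-centre, which is not allylic and bears no acidic hydrogen, is not touched. The step needs chemoselectivity for [4+2] addition over the ene reaction and against oxidation of the product furans: the 2-alkyl group raises the s-cis population, the (E)-geometry leaves the diene terminus open, 15 holds no trisubstituted alkene and no furan, and light and oxygen are removed before the base is added, so that no furan ever meets singlet oxygen.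

Step 11
Reactants: 18 furan A–furan B chloride
Product: 19 tert-butyl({4-[(4S)-5-[4-(3-iodopropyl)furan-2-yl]-4-methylpentyl]furan-2-yl}methoxy)dimethylsilane
Conditions: NaI, acetone, reflux, dark
Reagents that add atoms: sodium iodide, [Na+].[I-]
Why: Finkelstein halide exchange (SN2), driven by precipitation of NaCl from acetone; it is needed because zinc dust inserts into the iodide but not into the chloride.

Step 12
Reactants: 19 furan A–furan B iodide; 20 3-bromofuran
Product: 22 tert-butyl({4-[(4S)-5-{4-[3-(furan-3-yl)propyl]furan-2-yl}-4-methylpentyl]furan-2-yl}methoxy)dimethylsilane, via alkylzinc iodide 21 (not isolated)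
Conditions: Zn dust (activated by BrCH2CH2Br, TMSCl), THF, 40 °C; then 20, Pd(OAc)2 (3 mol%), SPhos (6 mol%), THF, rt → 50 °C
Reagents that add atoms: none
Why: Negishi coupling: zinc insertion into the primary iodide and palladium/SPhos-catalysed coupling with the heteroaryl bromide join C(sp3) to C3 of furan C; the silyl ether and the two 2,4-dialkylfurans are inert to the organozinc.

Step 13
Reactants: 22 tris-furan silyl ether
Product: 23 {4-[(4S)-5-{4-[3-(furan-3-yl)propyl]furan-2-yl}-4-methylpentyl]furan-2-yl}methanol
Conditions: TBAF, THF, 0 °C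
Reagents that add atoms: none
Why: Fluoride-induced cleavage of the primary silyl ether (strong Si–F bond) under conditions that leave the three furans untouched.

Step 14
Reactants: 23 tris-furan alcohol
Product: 24 4-[(4S)-5-{4-[3-(furan-3-yl)propyl]furan-2-yl}-4-methylpentyl]furan-2-carbaldehyde
Conditions: MnO2 (activated, excess), CH2Cl2, rt
Reagents that add atoms: none
Why: MnO2 oxidation of a furfurylic (heteroaryl-activated) primary alcohol should stop at the aldehyde and spare the electron-rich furans.

Step 15
Reactants: 24 tris-furan aldehyde; 25 ethyl 2-(triphenylphosphoranylidene)propanoate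
Product: 26 ethyl (2E)-3-{4-[(4S)-5-{4-[3-(furan-3-yl)propyl]furan-2-yl}-4-methylpentyl]furan-2-yl}-2-methylprop-2-enoate
Conditions: toluene, 80 °C
Reagents that add atoms: none
Why: Wittig reaction with a stabilised α-methyl ylide, which should deliver the trisubstituted (E)-enoate (ester trans to the furan) as in the target.

Step 16
Reactants: 26 ethyl ester
Product: 27 (2E)-3-{4-[(4S)-5-{4-[3-(furan-3-yl)propyl]furan-2-yl}-4-methylpentyl]furan-2-yl}-2-methylprop-2-enoic acid (CNP0088458.1)
Conditions: LiOH, THF/MeOH/H2O, rt; then 1 M HCl to pH 3, 0 °C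
Reagents that add atoms: lithium hydroxide, [Li+].[OH-]
Why: Saponification by addition–elimination of hydroxide at the ester carbonyl, followed by brief cold acidification that the furans should tolerate; the (E)-alkene and the stereocentre are not affected.

**Compound list**

1 | (S)-citronellal, (3S)-3,7-dimethyloct-6-enal | CC(C)=CCC[C@H](C)CC=O | starting material
2 | (S)-4,8-dimethylnon-7-en-1-yne | CC(C)=CCC[C@H](C)CC#C | intermediate
3 | (S)-4-methylhept-6-yn-1-ol | OCCC[C@H](C)CC#C | intermediate
4 | (S)-7-iodo-4-methylhept-1-yne | ICCC[C@H](C)CC#C | intermediate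
5 | 2-[(1E,4S)-7-iodo-4-methylhept-1-en-1-yl]-4,4,5,5-tetramethyl-1,3,2-dioxaborolane | ICCC[C@H](C)C/C=C/B1OC(C)(C)C(C)(C)O1 | intermediate
6 | (tert-butyldimethylsilyloxy)acetaldehyde | CC(C)(C)[Si](C)(C)OCC=O | starting material
7 | 1-(triphenylphosphoranylidene)propan-2-one | CC(=O)C=P(c1ccccc1)(c1ccccc1)c1ccccc1 | starting material
8 | (E)-5-[(tert-butyldimethylsilyl)oxy]pent-3-en-2-one | CC(=O)/C=C/CO[Si](C)(C)C(C)(C)C | intermediate
9 | (3E)-5-[(tert-butyldimethylsilyl)oxy]penta-1,3-dien-2-yl trifluoromethanesulfonate | C=C(OS(=O)(=O)C(F)(F)F)/C=C/CO[Si](C)(C)C(C)(C)C | intermediate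
10 | alkylzinc iodide formed in the flask from 5 | I[Zn]CCC[C@H](C)C/C=C/B1OC(C)(C)C(C)(C)O1 | intermediate
11 | tert-butyldimethyl{[(2E,8S,10E)-8-methyl-4-methylidene-11-(4,4,5,5-tetramethyl-1,3,2-dioxaborolan-2-yl)undeca-2,10-dien-1-yl]oxy}silane | CC(C)(C)[Si](C)(C)OC/C=C/C(=C)CCC[C@H](C)C/C=C/B1OC(C)(C)C(C)(C)O1 | intermediate
12 | 5-chloropent-1-yne | C#CCCCCl | starting material
13 | (Z)-9-(2-bromo-5-chloropent-1-en-1-yl)-9-borabicyclo[3.3.1]nonane, formed in the flask | ClCCC/C(Br)=C/B1C2CCCC1CCC2 | intermediate
14 | 2-bromo-5-chloropent-1-ene | C=C(Br)CCCCl | intermediate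
15 | tert-butyl{[(2E,8S,10E)-15-chloro-8-methyl-4,12-dimethylidenepentadeca-2,10-dien-1-yl]oxy}dimethylsilane | CC(C)(C)[Si](C)(C)OC/C=C/C(=C)CCC[C@H](C)C/C=C/C(=C)CCCCl | intermediate
16 | tert-butyl({5-[(4S)-5-[5-(3-chloropropyl)-3,6-dihydro-1,2-dioxin-3-yl]-4-methylpentyl]-3,6-dihydro-1,2-dioxin-3-yl}methoxy)dimethylsilane, mixture of isomers at the two peroxide carbons, formed in the flask | CC(C)(C)[Si](C)(C)OCC1OOCC(=C1)CCC[C@H](C)CC1OOCC(=C1)CCCCl | intermediate
17 | bis[(2Z)-4-hydroxy-2-enal] from opening of both peroxides of 16, each formyl group cis to its carbinol carbon, formed in the flask | CC(C)(C)[Si](C)(C)OCC(O)/C=C(\C=O)CCC[C@H](C)CC(O)/C=C(\C=O)CCCCl | intermediate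
18 | tert-butyl({4-[(4S)-5-[4-(3-chloropropyl)furan-2-yl]-4-methylpentyl]furan-2-yl}methoxy)dimethylsilane | CC(C)(C)[Si](C)(C)OCc1cc(CCC[C@H](C)Cc2cc(CCCCl)co2)co1 | intermediate
19 | tert-butyl({4-[(4S)-5-[4-(3-iodopropyl)furan-2-yl]-4-methylpentyl]furan-2-yl}methoxy)dimethylsilane | CC(C)(C)[Si](C)(C)OCc1cc(CCC[C@H](C)Cc2cc(CCCI)co2)co1 | intermediate
20 | 3-bromofuran | Brc1ccoc1 | starting material
21 | alkylzinc iodide formed in the flask from 19 | CC(C)(C)[Si](C)(C)OCc1cc(CCC[C@H](C)Cc2cc(CCC[Zn]I)co2)co1 | intermediate
22 | tert-butyl({4-[(4S)-5-{4-[3-(furan-3-yl)propyl]furan-2-yl}-4-methylpentyl]furan-2-yl}methoxy)dimethylsilane | CC(C)(C)[Si](C)(C)OCc1cc(CCC[C@H](C)Cc2cc(CCCc3ccoc3)co2)co1 | intermediate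
23 | {4-[(4S)-5-{4-[3-(furan-3-yl)propyl]furan-2-yl}-4-methylpentyl]furan-2-yl}methanol | OCc1cc(CCC[C@H](C)Cc2cc(CCCc3ccoc3)co2)co1 | intermediate
24 | 4-[(4S)-5-{4-[3-(furan-3-yl)propyl]furan-2-yl}-4-methylpentyl]furan-2-carbaldehyde | O=Cc1cc(CCC[C@H](C)Cc2cc(CCCc3ccoc3)co2)co1 | intermediate
25 | ethyl 2-(triphenylphosphoranylidene)propanoate | CCOC(=O)C(C)=P(c1ccccc1)(c1ccccc1)c1ccccc1 | starting material
26 | ethyl (2E)-3-{4-[(4S)-5-{4-[3-(furan-3-yl)propyl]furan-2-yl}-4-methylpentyl]furan-2-yl}-2-methylprop-2-enoate | C/C(=C\c1cc(CCC[C@H](C)Cc2cc(CCCc3ccoc3)co2)co1)C(=O)OCC | intermediate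
27 | (2E)-3-{4-[(4S)-5-{4-[3-(furan-3-yl)propyl]furan-2-yl}-4-methylpentyl]furan-2-yl}-2-methylprop-2-enoic acid, CNP0088458.1 | C/C(=C\c1cc(CCC[C@H](C)Cc2cc(CCCc3ccoc3)co2)co1)C(=O)O | target

**Step count**

Total: 16 steps (steps 5, 6 and 8 make the two side fragments). Longest linear sequence: 13 steps from (S)-citronellal (steps 1–4, 7, 9–16).

**Steps most likely to fail**

1. Step 10. The ene pathway (hydroperoxide formation at the CH2 groups flanking each diene) and radical autoxidation may outrun the cycloaddition at one of the dienes. The two dienes may also react at unequal rates, so that the long irradiation needed for the slower one degrades the dioxine formed first. The fallback gives up the oxygenation and builds rings A and B one at a time by non-oxidative, known chemistry; it sets out from 3 and comes back at 18. Alkynol 3 is coupled with bromoalkene 14 (Sonogashira; PdCl2(PPh3)2, CuI, Et3N, rt) to the enynol F1. The 1,1-disubstituted alkene of the enyne is dihydroxylated (K2OsO4·2H2O cat., N-methylmorpholine N-oxide, acetone/H2O) to the alkynediol F2. AgNO3 on silica gel (CH2Cl2, rt) should bring about 5-endo-dig attack of the primary hydroxyl on the alkyne and loss of water to the furan B alcohol F3, and I2/PPh3/imidazole converts it into the furan B iodide F4. Separately, commercial 4-bromofuran-2-carbaldehyde is reduced (NaBH4, MeOH) to (4-bromofuran-2-yl)methanol F5 and silylated (TBSCl, imidazole) to the bromofuran silyl ether F6. Zinc insertion into the iodide of F4 (the chloride stays) and Negishi coupling with F6 (Pd(OAc)2, SPhos, THF) attach ready-made furan A and give 18.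

2. Step 7. The dienyl triflate may ionise, hydrolyse or polymerise before oxidative addition, and the alkylpalladium intermediate may undergo β-hydride elimination or protonation, so that the chain ends as alkene or alkane instead of the diene. The fallback makes the C(sp3)–C(sp2) bond by acylation and adds the methylene carbon afterwards, which also dispenses with triflate 9; it sets out from 5 (through its zinc reagent 10) and comes back at 11. Aldehyde 6 and S-ethyl (triphenylphosphoranylidene)thioacetate give the thioester F7. Fukuyama coupling of 10 with F7 (PdCl2(PPh3)2, THF/toluene, rt) should give the enone F8. Methylenation of the ketone with the Zn/CH2Br2/TiCl4 reagent (Takai–Lombardo), which is non-basic and tolerates the boronate and the silyl ether, gives 11.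

3. Step 12. Zinc insertion may stay incomplete on this late, precious material, and the alkylzinc may be lost by protonation or β-hydride elimination before it couples with the volatile, electron-rich 3-bromofuran. The fallback joins the two halides directly, without a preformed organometallic, by nickel-catalysed reductive cross-electrophile coupling; it sets out from 19 and 20 and comes back at 22. The conditions are NiBr2·glyme, 4,4′-di-tert-butyl-2,2′-bipyridine, Mn powder, NaI, DMA, 60 °C, and no new compound is made on this path (none F0).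

**Further compounds**

F1 | step 10 | (S)-11-chloro-4-methyl-8-methylideneundec-6-yn-1-ol | OCCC[C@H](C)CC#CC(=C)CCCCl
F2 | step 10 | (4S)-11-chloro-8-(hydroxymethyl)-4-methylundec-6-yne-1,8-diol | OCCC[C@H](C)CC#CC(O)(CO)CCCCl
F3 | step 10 | (S)-5-[4-(3-chloropropyl)furan-2-yl]-4-methylpentan-1-ol | OCCC[C@H](C)Cc1cc(CCCCl)co1
F4 | step 10 | 4-(3-chloropropyl)-2-[(2S)-5-iodo-2-methylpentyl]furan | ICCC[C@H](C)Cc1cc(CCCCl)co1
F5 | step 10 | (4-bromofuran-2-yl)methanol | OCc1cc(Br)co1
F6 | step 10 | [(4-bromofuran-2-yl)methoxy](tert-butyl)dimethylsilane | CC(C)(C)[Si](C)(C)OCc1cc(Br)co1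
F7 | step 7 | S-ethyl (E)-4-[(tert-butyldimethylsilyl)oxy]but-2-enethioate | CCSC(=O)/C=C/CO[Si](C)(C)C(C)(C)C
F8 | step 7 | (2E,8S,10E)-1-[(tert-butyldimethylsilyl)oxy]-8-methyl-11-(4,4,5,5-tetramethyl-1,3,2-dioxaborolan-2-yl)undeca-2,10-dien-4-one | CC(C)(C)[Si](C)(C)OC/C=C/C(=O)CCC[C@H](C)C/C=C/B1OC(C)(C)C(C)(C)O1
F0 | step 12 | none | none
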